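**Retrosynthetic overview**
1. The C7–OAc bond is cut last. The equatorial acetate comes from a direct allylic C–H acetoxylation (C–O bond formation) of the 7-deoxy diene imide.
2. The C8=C17 alkene comes from dehydration of the 8α tertiary alcohol left behind when the lactone is opened.
3. The C12=C13 alkene comes from a Wittig reaction of the lactol of 2α-chlorosclareolide with the ylide made from maleimide and PPh3.
4. The C2–Cl bond comes from a site-selective aliphatic C–H chlorination of (+)-sclareolide.
5. Ring order: no ring is built. Rings A and B are bought in (+)-sclareolide (its lactone ring is opened), and the imide ring is bought in maleimide.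

Assumption: labdane numbering and α/β face labels (β = face of the C10 methyl) are used for all compounds, and the N-chloroamide of step 1 is bought as a reagent.

**Step 1**
Reactants: 1 (+)-sclareolide
Product: 2 2α-chlorosclareolide
Conditions: N-chloro-N-tert-butyl-3,5-bis(trifluoromethyl)benzamide (1.2 equiv), Cs2CO3 (1 equiv), PhH, white light, 55 °C
Reagents that add atoms: N-chloro-N-tert-butyl-3,5-bis(trifluoromethyl)benzamide, CC(C)(C)N(Cl)C(=O)c1cc(cc(c1)C(F)(F)F)C(F)(F)F
Why: Radical-chain aliphatic C–H chlorination with an N-chloroamide: the bulky, electrophilic amidyl radical takes a hydrogen of the C2 methylene, which is the least hindered one and the one farthest from the electron-withdrawing lactone, and the planar C2 radical then takes chlorine from the reagent on its equatorial α side because the axial β side is walled off by the C4 and C10 methyl groups, so the 2α (2S) centre is set here.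

**Step 2**
Reactants: 2 2α-chlorosclareolide
Product: 4 2α-chlorosclareolide lactol (anomeric mixture), via diisobutylaluminium lactolate 3 (not isolated)
Conditions: i-Bu2AlH (1.1 equiv), CH2Cl2, −78 °C; aq. potassium sodium tartrate
Reagents that add atoms: none
Why: Partial lactone reduction with a dialkylaluminium hydride: the tetrahedral aluminium lactolate 3 does not collapse at −78 °C, so only one hydride is delivered, the unactivated secondary chloride is untouched, and the new C12 hemiacetal centre needs no control because it becomes sp2 in step 3.

**Step 3**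
Reactants: 4 2α-chlorosclareolide lactol; 5 maleimide
Product: 8 (12E)-2α-chloro-8α-hydroxylabd-12-ene-15,16-imide, via phosphorus ylide 6 (not isolated), via open hydroxy aldehyde 7 (not isolated)
Conditions: 5 (1.3 equiv), PPh3 (1.3 equiv), THF, 65 °C, 1 h; then 4, PhCO2H (10 mol %), THF/EtOH, 75 °C
Reagents that add atoms: none
Why: Wittig olefination with a stabilised ylide: PPh3 adds to maleimide and a proton shift gives ylide 6, which intercepts the small equilibrium amount of open hydroxy aldehyde 7, and the reversible addition typical of stabilised ylides gives the E alkene (C11 trans to the C16 carbonyl) without touching any stereocentre.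

**Step 4**
Reactants: 8 (12E)-2α-chloro-8α-hydroxylabd-12-ene-15,16-imide
Product: 10 (12E)-2α-chlorolabda-8(17),12-diene-15,16-imide, via C8 chlorosulfite 9 (not isolated)
Conditions: SOCl2 (2 equiv), pyridine (10 equiv), CH2Cl2, −78 to −30 °C
Reagents that add atoms: none
Why: Chlorosulfite formation and E2 elimination: the equatorial C8–O bond of 9 has no antiperiplanar ring C–H bond, whereas a C17 methyl C–H bond can always reach that alignment, so pyridine removes a methyl proton and the exocyclic 8(17)-alkene forms in preference to the ring alkenes, while imide, enimide and the C2 chloride are inert at low temperature.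

**Step 5**
Reactants: 10 (12E)-2α-chlorolabda-8(17),12-diene-15,16-imide
Product: 12 (12E)-7β-acetoxy-2α-chlorolabda-8(17),12-diene-15,16-imide (target), via allylpalladium chloride 11 (not isolated)
Conditions: Pd(OAc)2 (10 mol %), LiCl (20 mol %), LiOAc (2 equiv), p-benzoquinone (2 equiv), AcOH, 45 °C
Reagents that add atoms: acetic acid, CC(=O)O
Why: Proposed new method: chloride-gated, outer-sphere allylic C–H acetoxylation of an exocyclic methylene; electrophilic divalent palladium binds the C8=C17 alkene on the open α face (the β face is covered by the axial C10 methyl) and removes the axial 7α-hydrogen, the only allylic methylene C–H bond aligned with the π system (the tertiary C9–H is far slower), to give allylpalladium chloride 11 with the metal on the α face; chloride and quinone fill the remaining sites, so acetate cannot migrate from the metal and must attack from outside, anti to palladium, that is from the β face, which makes the C7–O bond and sets the equatorial 7β (7S) acetate, opposite to the 7α outcome of ene-type oxidants; attack at C7 rather than C17 is expected because the quinone-bound allyl unit carries more positive charge at its secondary end, because the late transition state profits from the better-bound 1,1-disubstituted alkene on zerovalent palladium, and because a CH2OAc group at C17 would be wedged against C11, while fast re-oxidation of zerovalent palladium by the quinone keeps the kinetic product from re-ionising; the closest known reaction types are the palladium/benzoquinone allylic C–H acetoxylation of terminal and cyclic alkenes and the chloride-controlled anti acetoxylation of allylpalladium intermediates in the 1,4-diacetoxylation of dienes, and the two have not been combined to place an acetate anti to the metal on a ring carbon next to an exocyclic methylene.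

**Compound list**
1 | (+)-sclareolide, (3aR,5aS,9aS,9bR); trans-decalin with 10β-methyl, 5α-H, 9α-H, 8β-methyl and 8α-O of a γ-lactone | C[C@@]12CC[C@H]3C(C)(C)CCC[C@]3(C)[C@H]1CC(=O)O2 | starting material
2 | 2α-chlorosclareolide: 1 with an equatorial (α, 2S) chlorine at C2 of ring A | C[C@@]12CC[C@H]3C(C)(C)C[C@H](Cl)C[C@]3(C)[C@H]1CC(=O)O2 | intermediate
3 | diisobutylaluminium lactolate of 2 (Al–O at C12, both C12 epimers, not isolated) | C[C@@]12CC[C@H]3C(C)(C)C[C@H](Cl)C[C@]3(C)[C@H]1CC(O[Al](CC(C)C)CC(C)C)O2 | intermediate
4 | 2α-chlorosclareolide lactol (12-hydroxy-8α,12-epoxide, mixture of C12 anomers) | C[C@@]12CC[C@H]3C(C)(C)C[C@H](Cl)C[C@]3(C)[C@H]1CC(O)O2 | intermediate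
5 | maleimide (1H-pyrrole-2,5-dione) | O=C1C=CC(=O)N1 | starting material
6 | 3-(triphenyl-λ5-phosphanylidene)pyrrolidine-2,5-dione (stabilised ylide, not isolated) | O=C1CC(=P(c2ccccc2)(c2ccccc2)c2ccccc2)C(=O)N1 | intermediate
7 | open-chain tautomer of 4: 8α-hydroxy C12 aldehyde with 2α-Cl, 8β-methyl and 9α-H (not isolated) | C[C@@]1(O)CC[C@H]2C(C)(C)C[C@H](Cl)C[C@]2(C)[C@H]1CC=O | intermediate
8 | (12E)-2α-chloro-8α-hydroxylabd-12-ene-15,16-imide (3-alkylidenepyrrolidine-2,5-dione, C11 trans to the C16 carbonyl) | C[C@@]1(O)CC[C@H]2C(C)(C)C[C@H](Cl)C[C@]2(C)[C@H]1C/C=C1\CC(=O)NC1=O | intermediate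
9 | C8 (8α) chlorosulfite of 8 (not isolated) | C[C@@]1(OS(=O)Cl)CC[C@H]2C(C)(C)C[C@H](Cl)C[C@]2(C)[C@H]1C/C=C1\CC(=O)NC1=O | intermediate
10 | (12E)-2α-chlorolabda-8(17),12-diene-15,16-imide (exocyclic C8=C17 methylene, 9α-H) | C=C1CC[C@H]2C(C)(C)C[C@H](Cl)C[C@]2(C)[C@H]1C/C=C1\CC(=O)NC1=O | intermediate
11 | (C7–C8–C17 allyl)palladium chloride with Pd on the α face, SMILES drawn as its C17 σ-bonded form (not isolated) | Cl[Pd]CC1=CC[C@H]2C(C)(C)C[C@H](Cl)C[C@]2(C)[C@H]1C/C=C1\CC(=O)NC1=O | intermediate
12 | (12E)-7β-acetoxy-2α-chlorolabda-8(17),12-diene-15,16-imide, (2S,5S,7S,9R,10S), CNP0220384.1 | C=C1[C@@H](OC(C)=O)C[C@H]2C(C)(C)C[C@H](Cl)C[C@]2(C)[C@H]1C/C=C1\CC(=O)NC1=O | target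

**Total step count:** 5. **Longest linear sequence:** 5 steps (1 to 12).

**Three steps most likely to fail**

*Step 5 (the proposed new step).*
- Main risks: acetate may attack the primary C17 end and give the ring alkene with a CH2OAc group. Chloride may slow C–H cleavage. Inner-sphere delivery may leak to the 7α epimer. The allyl complex may lose hydride to give a diene.
- The fallback sets out from 10 and comes back at 12.
- A Riley oxidation of 10 (SeO2 0.5 equiv, t-BuOOH, CH2Cl2, 23 °C) runs by ene reaction and [2,3]-shift on the α face. It gives, with full control of position, the axial 7α-allylic alcohol F1.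
- A Mitsunobu reaction (PPh3, DIAD, AcOH 5 equiv, THF, 0 °C) then displaces the axial, π-aligned oxyphosphonium group from the β face with inversion and gives 12.
- The excess of acetic acid keeps the far less acidic imide N–H from competing.

*Step 3.*
- Main risks: the lactol of a tertiary alcohol opens only to a small extent, so the olefination may be slow. The free 8α-hydroxyl may also add to the new enimide to close a tetrahydrofuran.
- The fallback sets out from 2 and comes back at 10, so the alcohol is removed before the olefination.
- Aminolysis of 2 (MeNH(OMe)·HCl, AlMe3, CH2Cl2) gives the hydroxy Weinreb amide F2.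
- SOCl2/pyridine at −78 °C gives the exocyclic-alkene Weinreb amide F3.
- i-Bu2AlH at −78 °C gives the free aldehyde F4.
- F4 reacts with ylide 6 (made beforehand from 5 and PPh3) in EtOH to give 10.

*Step 4.*
- Main risk: elimination may leak to the ring alkenes (C7=C8 or C8=C9), which are hard to separate from 10.
- The fallback sets out from 8 and comes back at 12. It uses the ring alkene on purpose.
- p-TsOH·H2O (10 mol %) in toluene at 70 °C gives the trisubstituted C7=C8 alkene F5.
- m-CPBA/NaHCO3 epoxidises it on the open α face and leaves the electron-poor enimide alone, which gives the 7α,8α-epoxide F6.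
- Diethylaluminium 2,2,6,6-tetramethylpiperidide (3 equiv, one is spent on the N–H) removes a C17 methyl proton. This opens the epoxide to the 7α-allylic alcohol F1.
- F1 is inverted to 12 by the Mitsunobu reaction with acetic acid described above.

**Further compounds**
F1 | step 5 | (12E)-2α-chloro-7α-hydroxylabda-8(17),12-diene-15,16-imide (axial allylic alcohol) | C=C1[C@H](O)C[C@H]2C(C)(C)C[C@H](Cl)C[C@]2(C)[C@H]1C/C=C1\CC(=O)NC1=O
F2 | step 3 | 2α-chloro-8α-hydroxy C12 N-methoxy-N-methylamide (ring-opened 2) | C[C@@]1(O)CC[C@H]2C(C)(C)C[C@H](Cl)C[C@]2(C)[C@H]1CC(=O)N(C)OC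
F3 | step 3 | 2α-chloro-8(17)-ene C12 N-methoxy-N-methylamide | C=C1CC[C@H]2C(C)(C)C[C@H](Cl)C[C@]2(C)[C@H]1CC(=O)N(C)OC
F4 | step 3 | 2α-chloro-8(17)-en-12-al | C=C1CC[C@H]2C(C)(C)C[C@H](Cl)C[C@]2(C)[C@H]1CC=O
F5 | step 4 | (12E)-2α-chlorolabda-7,12-diene-15,16-imide | CC1=CC[C@H]2C(C)(C)C[C@H](Cl)C[C@]2(C)[C@H]1C/C=C1\CC(=O)NC1=O
F6 | step 4 | (12E)-2α-chloro-7α,8α-epoxylabd-12-ene-15,16-imide | C[C@@]12O[C@@H]1C[C@H]3C(C)(C)C[C@H](Cl)C[C@]3(C)[C@H]2C/C=C1\CC(=O)NC1=O
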